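## Structural features

The target is a labdane-type diterpenoid: a decalin (ring A: C1–C5 and C10; ring B: C5–C10) with a five-carbon chain on C9 that ends in a methyl ester (C15), a free carboxylic acid (C19) and a methyl group on C4, a methyl group (C20) on C10 and an exocyclic methylene (C17) on C8. The ring fusion is cis: H5 and the C10 methyl lie on one face, and the C4 carboxyl, the C5–C6 bond and the C10–C9 bond all lie on the other face of ring A. C4, C5, C10 and C9 are four contiguous stereocentres, two of them quaternary (C4 and C10, in a 1,3-relation across C5). The fifth centre, C13 (R), sits three bonds out in the chain, cannot be induced from the ring and has to be brought in. Fragile points are the C8=C17 alkene (hydrogenation, acid-promoted migration into ring B), the CO2H/CO2CH3 pair (no late saponification or esterification is possible), C9 whenever C8 is a carbonyl, and C5 whenever C6 is a carbonyl or part of an enone. The real difficulty is to set C4, C5 and C10 relative to one another on a cis-fused, doubly quaternary ring A, and then to attach the chain to C9, next to quaternary C10 and cis to its methyl. The key step exploits the all-cis arrangement on ring A: a three-atom tether C4–C19(=O)–O–C6 can hold a C6=C9 enone over the C5=C10 alkene and deliver both carbons from the carboxyl face, closing a γ-lactone and a cyclobutane whose later cleavage at C6–C9 leaves exactly the two carbons ring B needs.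

## Logic of the disconnections

21 from 20. The C8=C17 bond is cut first. The exocyclic alkene is the group most exposed to acid, hydrogenation and migration, so it is made last from the C8 ketone of 20. The gain is a ketone that also explains how C9 was functionalised. The demand is a methylenation that leaves the free C4 acid, the C15 ester and the C9 centre (α to the carbonyl) untouched.

20 from 19. Two hydrogens are removed across C6–C7 and the C4 acid is masked as a benzyl ester. The C6=C7 alkene of 19 blocks C7, so C8 can be enolised only towards C9, and the benzyl group keeps the ring carboxyl apart from the chain ester. One hydrogenation undoes both, so the masking costs no separate deprotection. The demand is that the ketone and C9 are not touched.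

19 from 14 and 17. The C9–C11 bond is cut. This separates the bicyclic core from a chain that carries C13 from the chiral pool, and it isolates the one ring stereocentre (C9) that the tether of the key step cannot reach. The forward step must alkylate an enolate carbon next to quaternary C10 with an unactivated primary iodide, on the face of the C10 methyl.

17 from 16 from 15. Only functional groups change: iodide from alcohol, alcohol from the acid end of 15, so the acid carbon becomes C11 and the ester carbon stays C15. The arrangement in space at C13 is unchanged (the descriptor goes from R in 16 to S in 17 by priority only). The demand is a reduction that tells the acid from the ester.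

14 from 13 from 9. The benzyl group is removed, the C6=C7 bond is cut (aldol condensation in reverse), the C6–C9 bond is re-formed (retro-aldol in reverse) and the C19–O–C6 lactone is closed. Ring B collapses into a cyclobutane and a γ-lactone, and the C5/C10 problem becomes the problem of making 9. The forward cascade must use hydroxide in water, because an alkoxide in an alcohol would leave a hindered ester on C4 that could no longer be told from the chain ester. It must also be mild enough to keep H5, which lies next to the C6 aldehyde and then γ to the enone.

9 from 8. The key disconnection cuts C5–C6 and C9–C10, the two cyclobutane bonds that belong neither to ring A nor to the enone. What remains is one ring A alkene and an enone tied to the C4 carboxyl, so C5, C10 and their relation to C4 are traced back to C4 alone. The forward step needs addition across C5=C10 from the carboxyl face in the straight sense, and it needs the enol ester to fold into the rotamer a lactone requires.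

8 from 6 and 7. The O–C6 bond of the enol ester is cut. Adding the carboxyl of 6 to the triple bond of 7 places the oxygen on C6 by construction and needs no acid chloride. Acylating a ketone enolate whose oxygen sits on C8 would give the wrong enol ester, so that route is not taken. The demand is only that the addition stops at the mono-adduct; the alkene geometry does not matter.

6 from 5 from 4 from 3 from 1. The single enantiomer is traced through salt 5 to racemate 4. Removing two hydrogens from C2–C3 of 4 gives 3, and cutting the C4–CH3 bond of 3 with rearomatisation gives 1. The quaternary carbon, its carboxyl and the C5=C10 alkene with the C10 methyl all come from one cheap arene. The forward steps must hydrogenate the disubstituted alkene and spare the trisubstituted one, and the resolution must deliver the S acid.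

## Other disconnections considered

Alternative 1: The cut runs through C5–C10 and C3–C4 and opens both rings at once, back to the acyclic triene A1 (Z-2-methyl enoate C4=C5, diene C10=C1–C2=C3, with the chain and a silyl-protected C8 oxygen already on the C6–C9 tether). Heating A1 would close rings A and B in one intramolecular Diels–Alder reaction to the cis-fused octalin A2.
- In its favour: the Z geometry of the dienophile translates directly into the cis relation of the C4 carboxyl and C6. The C9 chain with C13 is in place before any ring exists, so no enolate next to quaternary C10 has to be alkylated; on this point the alternative is the better plan. A thermal, concerted step needs no photochemical equipment and belongs to a far better precedented reaction class than the tether of the chosen key step, which is again better.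
- Equal points: the two carboxyls are told apart as benzyl and methyl esters, and the end game (C8 oxidation, methylenation beside an epimerisable C9) carries the same risk.
- Against it: the diene terminus C10 is fully substituted, so either the methyl or the tether must point inward in the s-cis conformer. The dienophile is trisubstituted with its ester on the carbon remote from the tether, and two quaternary carbons (C4 and C10) are formed, each in a different new bond. Such a cycloaddition would be expected to need temperatures at which 1,5-hydrogen shift in the diene and Z/E isomerisation of the enoate (which would invert C4) become possible.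
- Stereochemistry: it must win two independent contests, cis against trans fusion and the face of the diene relative to C9. The tether of the chosen plan decides both faces through one element.
- Step economy: A1 demands a Z-trisubstituted enoate, a defined C8/C9 pair and an E diene, a longer sequence than the six steps to 9. A2 still needs hydrogenation of C1=C2 with debenzylation, desilylation, oxidation and methylenation.

Alternative 2: The cut removes the C10 methyl (C10–C20) and the C5–C6 bond, leading back to the achiral iodo enone A3. Me3Al with Cu(OTf)2 and a chiral phosphoramidite would add the methyl group to C10. The aluminium enolate, turned into an ate complex with MeLi, would then close ring B by displacing the iodide at C6, giving the cis-fused decalone A4.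
- In its favour: the absolute configuration comes from a catalyst and no material is discarded in a resolution, which is better than the chosen plan. Conjugate methylation of 3-substituted cyclohexenones to quaternary centres is a well-precedented reaction class, also better. A3 is short to make.
- Equal point: the cis fusion follows from a tethered ring closure in both plans.
- Against it: A4 contains neither the C4 quaternary centre nor the C9 chain. The C4 ketone would have to be homologated and methylated with control of C4 on a cis-decalin, for which A4 offers no firm bias. After unmasking C8 the ketone can be enolised towards C7 as well as C9, with unhindered C7 favoured, so the chain would need a blocking strategy.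
- Structure: the alternative fixes C5 and C10 but leaves two stereocentres and one regiochemical problem open. The chosen plan fixes C4, C5 and C10 together and leaves only C9, with C7 blocked by the enone.
- Mechanism and step economy: the alkylation of an aluminium enolate by an unactivated primary iodide is the weak half of the tandem step. The route is shorter up to the key step and clearly longer after it.

Alternative 3: The cut is the single bond C9–C10, leading back to the salicylate A5, a phenol (oxygen on C3, ester on C4, methyl on C10) that carries on C5 a chain ending in an allylic carbonate spanning C17–C8–C9. Pd2(dba)3 (zerovalent palladium) with a chiral bisphosphine would ionise the carbonate. The phenoxide would attack the allyl terminus C9 through its para carbon C10, closing ring B and giving the cyclohexadienone A6 with C8=CH2.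
- In its favour: the quaternary C10, the C9 centre with the complete chain and the exocyclic methylene all appear in one catalytic step. There is no late methylenation and C9 is never α to a carbonyl; on both points it is better than the chosen plan. The starting materials are simple arenes, which is equal.
- Against the key step: the catalyst must control C10 and the C9/C10 relation in a substrate that already holds C13. C-alkylation at the substituted para carbon must outrun O-alkylation, and attack must occur at the more substituted allyl terminus (helped by a six- against an eight-membered ring).
- Against the sequel: ring A of A6 still lacks the C4 methyl, the C5 hydrogen and the right oxidation level. C1=C2 and the tetrasubstituted C4=C5 must be reduced and the C3 oxygen removed in the presence of C8=C17, the most easily hydrogenated alkene in the molecule. Hydride would have to reach C5 from the face of the C10 methyl, C4 would be set by alkylating a β-keto ester with no element favouring the required face, and the tert-butyl ester would have to be cleaved by acid beside an alkene prone to migrate.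
- Comparison: the alternative sets C9 and C10 and leaves C4 and C5 open, the reverse of the chosen plan. The redox corrections after A6 make it the longer route.

Key step: step 6

Assumption: the S acid is taken to form the less soluble salt with one enantiomer of 1-phenylethylamine, which is chosen by trial.

Numbering: labdane numbers are used throughout; C19 is the carboxyl carbon on C4, C20 the methyl on C10, C17 the methylene carbon on C8.

## Steps

Step 1
Reactants: 1 3-methylbenzoic acid
Product: 3 rac-1,3-dimethylcyclohexa-2,5-diene-1-carboxylic acid, via dilithium dienediolate 2 (not isolated)
Conditions: Li, NH3(l)–THF, −78 °C; MeI, −78 °C → rt; aq. HCl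
Reagents that add atoms: iodomethane, CI
Why: Birch reduction of the benzoate gives the 1,4-dihydro enediolate 2, which is methylated at the carbon that carries the carboxylate (Birch reductive alkylation); this makes quaternary C4 as a racemate and leaves the C5=C10 alkene with its methyl in place.

Step 2
Reactants: 3 rac-1,3-dimethylcyclohexa-2,5-diene-1-carboxylic acid
Product: 4 rac-1,3-dimethylcyclohex-2-ene-1-carboxylic acid
Conditions: H2 (1 atm), RhCl(PPh3)3 (cat.), toluene–EtOH, rt
Reagents that add atoms: none
Why: Homogeneous hydrogenation with RhCl(PPh3)3 reduces a cis-disubstituted alkene (C2=C3) much faster than a trisubstituted one (C5=C10), and it does not isomerise the skipped diene; no stereocentre is formed.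

Step 3
Reactants: 4 rac-1,3-dimethylcyclohex-2-ene-1-carboxylic acid
Product: 5 1-phenylethanaminium (1S)-1,3-dimethylcyclohex-2-ene-1-carboxylate
Conditions: the appropriate enantiomer of 1-phenylethylamine (1 equiv), acetone, reflux → 5 °C; recrystallise
Reagents that add atoms: 1-phenylethylamine, CC(N)c1ccccc1
Why: Classical resolution through diastereomeric salts; the salt is recrystallised to constant rotation and the C4 configuration is to be confirmed by X-ray analysis of the salt, so the S centre is selected here and not created.

Step 4
Reactants: 5 1-phenylethanaminium (1S)-1,3-dimethylcyclohex-2-ene-1-carboxylate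
Product: 6 (1S)-1,3-dimethylcyclohex-2-ene-1-carboxylic acid
Conditions: 1 M HCl, Et2O, 0 °C
Reagents that add atoms: none
Why: Protonation releases the acid into the organic phase and keeps the amine in water; the quaternary centre cannot racemise.

Step 5
Reactants: 6 (1S)-1,3-dimethylcyclohex-2-ene-1-carboxylic acid; 7 but-3-yn-2-one
Product: 8 (1E)-3-oxobut-1-en-1-yl (1S)-1,3-dimethylcyclohex-2-ene-1-carboxylate
Conditions: DABCO (10 mol%), CH2Cl2, 0 °C → rt
Reagents that add atoms: none
Why: Tertiary-amine-catalysed conjugate addition of a carboxylic acid to an ynone (oxa-Michael addition through a β-ammonium enone) should give the E enol ester under thermodynamic control, with the oxygen on C6 by construction. Either alkene geometry is usable, because C6 and C9 lose their configuration in step 7.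

Step 6
Reactants: 8 (1E)-3-oxobut-1-en-1-yl (1S)-1,3-dimethylcyclohex-2-ene-1-carboxylate
Product: 9 (1R,2S,3S,6S,10R)-2-acetyl-1,6-dimethyl-4-oxatricyclo[4.3.1.0^{3,10}]decan-5-one
Conditions: hν (350 nm, Pyrex), degassed MeCN (0.01 M), 25–40 °C
Reagents that add atoms: none
Why: Proposed new method: n→π* excitation of the β-acyloxy enone and intersystem crossing give the enone triplet, whose oxygen-bearing β-carbon C6 bonds to C5 of the ring alkene and leaves a triplet 1,4-diradical (acyl-stabilised at C9, tertiary at C10) that closes C9–C10 after spin inversion. The closest known reaction type is the intramolecular enone–alkene [2+2] photocycloaddition of β-acyloxy and β-alkoxy enones that carry the alkene on a three-atom tether (the cycloaddition half of the de Mayo reaction), which obeys the rule of five; what is untested is a tether that runs through the acyl group of the enol ester. The lactone ring is closed in the first bond formation as a 5-exo-trig attack of C6 on C5, and the cyclobutane is closed by combination of the two radical centres. C5 and C10 are controlled by C4: the tether C4–C19–O is too short to reach the far face of ring A, so C6 and C9 are both delivered cis to the carboxyl. C6 is fixed by the cis fusion of the lactone on the cyclobutane, and C9 follows the E geometry of the enone only if ring closure outruns bond rotation, which does not matter because both centres are lost in step 7. The step needs straight instead of crossed addition, secured by the five-membered first closure onto the less substituted alkene carbon, and it needs the enol ester to react from its minor rotamer with C6 syn to C4. That rotamer should be within reach because the ester oxygen is also conjugated to the enone (a vinylogous anhydride, with a weaker rotamer preference than a simple ester) and because C4 is quaternary, while molecules excited in the extended rotamer relax by twisting about C6=C9 and are not lost. Light near 350 nm is chosen so that the saturated methyl ketone of the product, which could undergo α-cleavage or γ-hydrogen abstraction, does not absorb.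

Step 7
Reactants: 9 (1R,2S,3S,6S,10R)-2-acetyl-1,6-dimethyl-4-oxatricyclo[4.3.1.0^{3,10}]decan-5-one
Product: 13 (1S,4aS,8aR)-1,4a-dimethyl-6-oxo-1,2,3,4,4a,5,6,8a-octahydronaphthalene-1-carboxylic acid, via cyclobutanol acid 10 (not isolated), via keto aldehyde 11 (not isolated), via ketol 12 (not isolated)
Conditions: KOH (3 equiv), THF–H2O, 0 °C → rt; then 1 M HCl to pH 2
Reagents that add atoms: potassium hydroxide, [K+].[OH-]
Why: Hydroxide opens the strained γ-lactone, the freed C6 alkoxide cleaves C6–C9 by retro-aldol reaction (de Mayo fragmentation, driven by cyclobutane strain), and the methyl ketone enolate at C7 closes ring B onto the C6 aldehyde by a 6-(enolexo)-exo-trig aldol addition followed by E1cB dehydration. No new stereocentre remains; C5 and C10 are carried over, and the neighbouring carboxylate and the two quaternary neighbours should slow deprotonation at C5. Water without an alcohol is used so that the hindered C4 carboxyl ends as the acid and not as an ester.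

Step 8
Reactants: 13 (1S,4aS,8aR)-1,4a-dimethyl-6-oxo-1,2,3,4,4a,5,6,8a-octahydronaphthalene-1-carboxylic acid
Product: 14 benzyl (1S,4aS,8aR)-1,4a-dimethyl-6-oxo-1,2,3,4,4a,5,6,8a-octahydronaphthalene-1-carboxylate
Conditions: BnBr, K2CO3, DMF, rt
Reagents that add atoms: benzyl bromide, BrCc1ccccc1
Why: SN2 O-alkylation of the carboxylate takes place at the benzyl carbon and is indifferent to the hindrance at C4; the benzyl ester keeps the ring carboxyl apart from the chain ester and is removed without an extra step in step 12.

Step 9
Reactants: 15 (3R)-5-methoxy-3-methyl-5-oxopentanoic acid
Product: 16 methyl (3R)-5-hydroxy-3-methylpentanoate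
Conditions: BH3·SMe2, THF, 0 °C → rt; MeOH
Reagents that add atoms: none
Why: Borane reduces a carboxylic acid (through the acyloxyborane) much faster than an ester, so the acid carbon becomes C11 and the methyl ester stays as C15; the C13 centre is not touched.

Step 10
Reactants: 16 methyl (3R)-5-hydroxy-3-methylpentanoate
Product: 17 methyl (3S)-5-iodo-3-methylpentanoate
Conditions: I2, PPh3, imidazole, CH2Cl2, 0 °C → rt
Reagents that add atoms: iodine, II
Why: Appel-type iodination converts the primary alcohol into the iodide by SN2 at C11 under near-neutral conditions, which avoids lactonisation of the hydroxy ester; the descriptor at C13 becomes S only because the priorities change.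

Step 11
Reactants: 14 benzyl (1S,4aS,8aR)-1,4a-dimethyl-6-oxo-1,2,3,4,4a,5,6,8a-octahydronaphthalene-1-carboxylate; 17 methyl (3S)-5-iodo-3-methylpentanoate
Product: 19 benzyl (1S,4aR,5S,8aR)-5-[(3R)-5-methoxy-3-methyl-5-oxopentyl]-1,4a-dimethyl-6-oxo-1,2,3,4,4a,5,6,8a-octahydronaphthalene-1-carboxylate, via lithium enolate 18 (not isolated)
Conditions: LiN(iPr)2, THF, −78 °C; 17, DMPU, −78 → −20 °C
Reagents that add atoms: none
Why: Kinetic deprotonation of the enone can occur only at C9 (C7 is vinylic, H5 is shielded by two quaternary carbons), and the cross-conjugated lithium enolate is alkylated by the primary iodide in an SN2 reaction (α′-alkylation of an enone). C9 should be set by approach from the convex face of the cis-fused bicycle, the face of the C10 methyl, because the other face is closed by ring A with its C4 ester standing 1,3 to C9.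

Step 12
Reactants: 19 benzyl (1S,4aR,5S,8aR)-5-[(3R)-5-methoxy-3-methyl-5-oxopentyl]-1,4a-dimethyl-6-oxo-1,2,3,4,4a,5,6,8a-octahydronaphthalene-1-carboxylate
Product: 20 (1S,4aR,5S,8aR)-5-[(3R)-5-methoxy-3-methyl-5-oxopentyl]-1,4a-dimethyl-6-oxodecahydronaphthalene-1-carboxylic acid
Conditions: H2 (1 atm), 10% Pd/C, EtOAc, rt
Reagents that add atoms: none
Why: Heterogeneous hydrogenation saturates the C6=C7 enone alkene and cleaves the benzyl ester by hydrogenolysis in one operation; the ketone, the methyl ester and the C9 centre are inert under these neutral conditions.

Step 13
Reactants: 20 (1S,4aR,5S,8aR)-5-[(3R)-5-methoxy-3-methyl-5-oxopentyl]-1,4a-dimethyl-6-oxodecahydronaphthalene-1-carboxylic acid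
Product: 21 (1S,4aS,5R,8aR)-5-[(3R)-5-methoxy-3-methyl-5-oxopentyl]-1,4a-dimethyl-6-methylidenedecahydronaphthalene-1-carboxylic acid
Conditions: Ph3PCH3Br (3.5 equiv), KN(SiMe3)2 (3.3 equiv), THF, 0 °C; then 20, 0 °C → rt; aq. HCl to pH 3
Reagents that add atoms: methyltriphenylphosphonium bromide, C[P+](c1ccccc1)(c1ccccc1)c1ccccc1.[Br-]
Why: Wittig methylenation: the first equivalent of base turns the acid into its carboxylate, and the unstabilised ylide should add to the C8 ketone faster than it enolises it at low temperature, so C9 keeps its configuration; the methyl ester does not react with the ylide.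

## Compound list

1 | 3-methylbenzoic acid | Cc1cccc(c1)C(=O)O | starting material
2 | dilithium (3-methylcyclohexa-2,5-dien-1-ylidene)methanediolate | [Li+].[Li+].[O-]C([O-])=C1C=CCC(C)=C1 | intermediate
3 | rac-1,3-dimethylcyclohexa-2,5-diene-1-carboxylic acid | CC1=CC(C)(C(=O)O)C=CC1 | intermediate
4 | rac-1,3-dimethylcyclohex-2-ene-1-carboxylic acid | CC1=CC(C)(C(=O)O)CCC1 | intermediate
5 | 1-phenylethanaminium (1S)-1,3-dimethylcyclohex-2-ene-1-carboxylate (one amine enantiomer, its stereocentre left unspecified in the SMILES here and in step 3) | CC([NH3+])c1ccccc1.[O-]C(=O)[C@@]1(C)CCCC(C)=C1 | intermediate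
6 | (1S)-1,3-dimethylcyclohex-2-ene-1-carboxylic acid | OC(=O)[C@@]1(C)CCCC(C)=C1 | intermediate
7 | but-3-yn-2-one | CC(=O)C#C | starting material
8 | (1E)-3-oxobut-1-en-1-yl (1S)-1,3-dimethylcyclohex-2-ene-1-carboxylate | CC(=O)/C=C/OC(=O)[C@@]1(C)CCCC(C)=C1 | intermediate
9 | (1R,2S,3S,6S,10R)-2-acetyl-1,6-dimethyl-4-oxatricyclo[4.3.1.0^{3,10}]decan-5-one (acetyl on C9 trans to the lactone oxygen on C6) | CC(=O)[C@@H]1[C@H]2OC(=O)[C@@]3(C)CCC[C@]1(C)[C@@H]23 | intermediate
10 | 7-acetyl-8-hydroxy-2,6-dimethylbicyclo[4.2.0]octane-2-carboxylic acid, configuration of 9 (potassium salt in the flask) | CC(=O)[C@@H]1[C@@H](O)[C@H]2[C@@](C)(C(=O)O)CCC[C@@]12C | intermediate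
11 | (1S,2R,3S)-2-formyl-1,3-dimethyl-3-(2-oxopropyl)cyclohexane-1-carboxylic acid (potassium salt in the flask) | CC(=O)C[C@]1(C)CCC[C@](C)(C(=O)O)[C@@H]1C=O | intermediate
12 | (1S,4aS,8aR)-8-hydroxy-1,4a-dimethyl-6-oxodecahydronaphthalene-1-carboxylic acid, both C8 epimers (potassium salt in the flask) | O=C1CC(O)[C@@H]2[C@@](C)(CCC[C@]2(C)C(=O)O)C1 | intermediate
13 | (1S,4aS,8aR)-1,4a-dimethyl-6-oxo-1,2,3,4,4a,5,6,8a-octahydronaphthalene-1-carboxylic acid | O=C1C=C[C@@H]2[C@@](C)(CCC[C@]2(C)C(=O)O)C1 | intermediate
14 | benzyl (1S,4aS,8aR)-1,4a-dimethyl-6-oxo-1,2,3,4,4a,5,6,8a-octahydronaphthalene-1-carboxylate | O=C1C=C[C@@H]2[C@@](C)(CCC[C@]2(C)C(=O)OCc3ccccc3)C1 | intermediate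
15 | (3R)-5-methoxy-3-methyl-5-oxopentanoic acid (methyl hydrogen (R)-3-methylglutarate) | OC(=O)C[C@@H](C)CC(=O)OC | starting material
16 | methyl (3R)-5-hydroxy-3-methylpentanoate | OCC[C@@H](C)CC(=O)OC | intermediate
17 | methyl (3S)-5-iodo-3-methylpentanoate | ICC[C@@H](C)CC(=O)OC | intermediate
18 | lithium 5-(benzyloxycarbonyl)-5,8a-dimethyl-4a,5,6,7,8,8a-hexahydronaphthalen-2-olate, configuration of 14 | [Li+].[O-]C1=C[C@]2(C)CCC[C@](C)(C(=O)OCc3ccccc3)[C@@H]2C=C1 | intermediate
19 | benzyl (1S,4aR,5S,8aR)-5-[(3R)-5-methoxy-3-methyl-5-oxopentyl]-1,4a-dimethyl-6-oxo-1,2,3,4,4a,5,6,8a-octahydronaphthalene-1-carboxylate | O=C1C=C[C@@H]2[C@@](C)(CCC[C@]2(C)C(=O)OCc3ccccc3)[C@@H]1CC[C@@H](C)CC(=O)OC | intermediate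
20 | (1S,4aR,5S,8aR)-5-[(3R)-5-methoxy-3-methyl-5-oxopentyl]-1,4a-dimethyl-6-oxodecahydronaphthalene-1-carboxylic acid | O=C1CC[C@@H]2[C@@](C)(CCC[C@]2(C)C(=O)O)[C@@H]1CC[C@@H](C)CC(=O)OC | intermediate
21 | (1S,4aS,5R,8aR)-5-[(3R)-5-methoxy-3-methyl-5-oxopentyl]-1,4a-dimethyl-6-methylidenedecahydronaphthalene-1-carboxylic acid | C=C1CC[C@@H]2[C@@](C)(CCC[C@]2(C)C(=O)O)[C@@H]1CC[C@@H](C)CC(=O)OC | target

## Step count and least certain steps

Total: 13 steps. Longest linear sequence: 11 steps (steps 1–8 and 11–13, from 1); the chain branch is 2 steps (9 and 10).

Step 6 (key step, new method). Most likely failure: the excited enone relaxes by twisting about C6=C9 without ever adding, because the enol ester stays in its extended rotamer during the short triplet lifetime. Slower side processes then take over on long irradiation: a photochemical 1,3-acyl shift of the enol ester, or hydrogen transfer within the 1,4-diradical instead of ring closure. A triplet sensitiser such as thioxanthone would be a change of conditions only. The fallback replaces the ester tether by an ether, which has no rotamer barrier, and uses known chemistry. Acid 6 would be reduced with LiAlH4 to [(1S)-1,3-dimethylcyclohex-2-en-1-yl]methanol F1. F1 would add to 7 (PMe3 or DABCO cat., oxa-Michael addition) to give (3E)-4-{[(1S)-1,3-dimethylcyclohex-2-en-1-yl]methoxy}but-3-en-2-one F2. Irradiation at 350 nm would close the same two bonds; intramolecular [2+2] photocycloaddition of β-alkoxy enones that carry the alkene on the alkoxy oxygen is an established substrate class. The product is the cyclobutane-fused tetrahydrofuran 1-[(1R,2S,3S,6S,10R)-1,6-dimethyl-4-oxatricyclo[4.3.1.0^{3,10}]decan-2-yl]ethan-1-one F3. RuO4, made in the flask from RuCl3 (cat.) and NaIO4, would then oxidise the ether CH2 (C19) to the lactone carbonyl. The methine C6–H, on the cyclobutane and β to the acetyl group, should be less reactive. The route is rejoined at 9.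

Step 11. Most likely failure: slow SN2 reaction at an enolate carbon next to quaternary C10. Proton transfer (enolate equilibration, epimerisation at C5 through the dienolate) and O-alkylation could then compete, and facial selectivity at C9 could be incomplete. The fallback changes the nucleophile to an azaenolate, which is far more reactive towards unactivated primary iodides and keeps the same kinetic face. Enone 14 would be condensed with 1,1-dimethylhydrazine to benzyl (1S,4aS,8aR)-6-(2,2-dimethylhydrazinylidene)-1,4a-dimethyl-1,2,3,4,4a,5,6,8a-octahydronaphthalene-1-carboxylate F4. F4 would be deprotonated at C9 with LiN(iPr)2 and alkylated with 17 to benzyl (1S,4aR,5S,8aR)-6-(2,2-dimethylhydrazinylidene)-5-[(3R)-5-methoxy-3-methyl-5-oxopentyl]-1,4a-dimethyl-1,2,3,4,4a,5,6,8a-octahydronaphthalene-1-carboxylate F5. Two-phase hydrolysis with aqueous oxalic acid would free the ketone. The route is rejoined at 19.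

Step 7. Most likely failure: loss of configuration at C5, by enolisation of the C6 aldehyde before ring closure or by γ-deprotonation of the enone, if the dehydration needs more forcing base than planned. The fallback interrupts the cascade and changes the dehydration mechanism. From 9, LiOH in THF–H2O at 0 °C would be stopped at ketol 12, which would be isolated after acidification and dehydrated under acid catalysis (TsOH, toluene, 60 °C). The route is rejoined at 13 and no new compound is made.

Step 3. Most likely failure: co-crystallisation of both diastereomeric salts, so that the optical purity stays low. The fallback separates the enantiomers of 4 directly by preparative chromatography on a chiral stationary phase (supercritical CO2/MeOH, amylose carbamate phase). The route is rejoined at 6 and no new compound is made.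

Step 13. Most likely failure: enolisation of the α-branched C8 ketone by the basic ylide, giving incomplete conversion and epimerisation at C9. A rough conformational count does not clearly favour either C9 epimer, so equilibration cannot be relied on to repair this. The fallback changes from a basic phosphorus ylide to a non-basic titanium–zinc methylene reagent (Zn, CH2Br2, TiCl4, THF–CH2Cl2, 0 °C → rt; Takai–Lombardo methylenation), which is known to spare esters and epimerisable centres. It leads from 20 to 21 and makes no new compound.

## Further compounds

F1 | step 6 | [(1S)-1,3-dimethylcyclohex-2-en-1-yl]methanol | OC[C@@]1(C)CCCC(C)=C1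
F2 | step 6 | (3E)-4-{[(1S)-1,3-dimethylcyclohex-2-en-1-yl]methoxy}but-3-en-2-one | CC(=O)/C=C/OC[C@@]1(C)CCCC(C)=C1
F3 | step 6 | 1-[(1R,2S,3S,6S,10R)-1,6-dimethyl-4-oxatricyclo[4.3.1.0^{3,10}]decan-2-yl]ethan-1-one | CC(=O)[C@@H]1[C@H]2OC[C@@]3(C)CCC[C@]1(C)[C@@H]23
F4 | step 11 | benzyl (1S,4aS,8aR)-6-(2,2-dimethylhydrazinylidene)-1,4a-dimethyl-1,2,3,4,4a,5,6,8a-octahydronaphthalene-1-carboxylate | CN(C)N=C1C=C[C@@H]2[C@@](C)(CCC[C@]2(C)C(=O)OCc3ccccc3)C1
F5 | step 11 | benzyl (1S,4aR,5S,8aR)-6-(2,2-dimethylhydrazinylidene)-5-[(3R)-5-methoxy-3-methyl-5-oxopentyl]-1,4a-dimethyl-1,2,3,4,4a,5,6,8a-octahydronaphthalene-1-carboxylate | CN(C)N=C1C=C[C@@H]2[C@@](C)(CCC[C@]2(C)C(=O)OCc3ccccc3)[C@@H]1CC[C@@H](C)CC(=O)OC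
F0 | step 7 | none | none
F0 | step 3 | none | none
F0 | step 13 | none | none
A1 | alternative 1 | benzyl (2Z,8E)-6-[(tert-butyldimethylsilyl)oxy]-7-[(3R)-5-methoxy-3-methyl-5-oxopentyl]-2,8-dimethylundeca-2,8,10-trienoate | O=C(OCc1ccccc1)/C(C)=C\CC[C@H](O[Si](C)(C)C(C)(C)C)[C@@H](CC[C@@H](C)CC(=O)OC)/C(C)=C/C=C
A2 | alternative 1 | benzyl 6-[(tert-butyldimethylsilyl)oxy]-5-[(3R)-5-methoxy-3-methyl-5-oxopentyl]-1,4a-dimethyl-1,2,4a,5,6,7,8,8a-octahydronaphthalene-1-carboxylate, cis-fused, ring configuration of 21 | CC(C)(C)[Si](C)(C)O[C@H]1CC[C@@H]2[C@@](C)(C=CC[C@]2(C)C(=O)OCc3ccccc3)[C@@H]1CC[C@@H](C)CC(=O)OC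
A3 | alternative 2 | 3-{[2-(2-iodoethyl)-1,3-dioxolan-2-yl]methyl}cyclohex-2-en-1-one | O=C1C=C(CC2(CCI)OCCO2)CCC1
A4 | alternative 2 | cis-fused 8a′-methyloctahydrospiro[1,3-dioxolane-2,2′-naphthalen]-5′-one, C5 and C10 as in 21 | C12(OCCO1)CC[C@@H]3[C@@](C)(CCCC3=O)C2
A5 | alternative 3 | tert-butyl 2-hydroxy-6-[(7R)-9-methoxy-3-{[(methoxycarbonyl)oxy]methyl}-7-methyl-9-oxonon-3-en-1-yl]-5-methylbenzoate | Cc1ccc(O)c(C(=O)OC(C)(C)C)c1CCC(COC(=O)OC)=CCC[C@@H](C)CC(=O)OC
A6 | alternative 3 | tert-butyl 5-[(3R)-5-methoxy-3-methyl-5-oxopentyl]-4a-methyl-6-methylidene-2-oxo-2,4a,5,6,7,8-hexahydronaphthalene-1-carboxylate, C9 and C10 as in 21 | C=C1CCC2=C(C(=O)OC(C)(C)C)C(=O)C=C[C@@]2(C)[C@@H]1CC[C@@H](C)CC(=O)OC
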